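**Retrosynthetic overview**
1. The last disconnection is a Heck coupling between the ring F aryl chloride of the upper half (hexaacetate 24) and the 4-vinyl-2,3-trans-dihydrobenzofuran 37 (tetraacetate), followed by mild deacetylation. All methyl ethers are removed on the two halves before they are joined, so the acid-sensitive stilbene/dihydrobenzofuran array never meets a Lewis acid.
2. Feature used: the seven-membered ring (ring A–Ca–Cb–ring B–B1–Cc–ring A) and the upper dihydrofuran (ring B oxygen–Cd–Cc–B1) share the Cc–B1 bond. The O–C–B1 unit of resorcinol ring B and a Cc=Cd stilbene on ring A therefore give both rings in one oxidative phenol–stilbene (3+2) on seco stilbene 21.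
3. 21 is a (1S,2S)-1,1,2,2-tetraarylethane. Ca comes from Rh/diene arylation of the ring A nitroalkene. Cb comes from sparteine-controlled lithiation–borylation of the 2,2-diarylethyl carbamate with the ring F boronic ester, then stereoretentive arylation of the benzylic boronic ester with the ring B aryllithium. The stilbene is installed by Suzuki coupling on the ring A triflate.
4. Lower half: a donor/donor rhodium carbene C–H insertion sets C3; BBr3 demethylation equilibrates C2 to trans.
5. Ring order: lower dihydrofuran (step 20, separate branch); seven-membered ring and upper dihydrofuran together (step 13).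

Key step: step 13

Labels: ring A = dioxygenated ring carrying Ca and Cc; ring B = resorcinol ring carrying Cb (B1 = its carbon ortho to Cb that bonds to Cc); ring E = 4-oxyphenyl on Ca; ring F = 2-oxy-5-chlorophenyl on Cb; ring G = 4-oxyphenyl on Cd.

Assumption: the ligand enantiomers named in the two rhodium-catalysed asymmetric steps (3 and 20) are taken to give the drawn configurations; should the sense of induction be opposite on these substrates, the antipodal ligand is used and nothing else changes.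

**Upper half**

Step 1
Reactants: 1 2-hydroxy-4,6-dimethoxybenzaldehyde
Product: 2 2,4-dimethoxy-6-(methoxymethoxy)benzaldehyde
Conditions: NaH, MOMCl, DMF, 0 °C to rt
Reagents that add atoms: chloromethyl methyl ether, COCCl
Why: Williamson-type O-alkylation of the phenoxide masks the future stilbene position of ring A as a small, organolithium-stable methoxymethyl ether that can later be removed by acid without touching benzyl ethers.

Step 2
Reactants: 2 2,4-dimethoxy-6-(methoxymethoxy)benzaldehyde
Product: 3 (E)-1,5-dimethoxy-3-(methoxymethoxy)-2-(2-nitroethenyl)benzene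
Conditions: MeNO2, NH4OAc, 90 °C
Reagents that add atoms: nitromethane, C[N+](=O)[O-]
Why: Henry condensation with dehydration should give the conjugated (E)-nitroalkene, as it does for 2,4,6-trialkoxybenzaldehydes.

Step 3
Reactants: 3 (E)-1,5-dimethoxy-3-(methoxymethoxy)-2-(2-nitroethenyl)benzene; 4 4-methoxyphenylboronic acid
Product: 5 (S)-1,5-dimethoxy-3-(methoxymethoxy)-2-[1-(4-methoxyphenyl)-2-nitroethyl]benzene
Conditions: Rh(acac)(C2H4)2 (3 mol%), (R,R)-Ph-bod [(1R,4R)-2,5-diphenylbicyclo[2.2.2]octa-2,5-diene], KOH (10 mol%), dioxane/H2O 10:1, 60 °C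
Reagents that add atoms: none
Why: Hayashi–Miyaura rhodium-catalysed asymmetric conjugate addition of the arylboronic acid to the nitroalkene; the C2-symmetric diene selects the alkene face and so sets Ca (S).

Step 4
Reactants: 5 (S)-1,5-dimethoxy-3-(methoxymethoxy)-2-[1-(4-methoxyphenyl)-2-nitroethyl]benzene
Product: 6 (S)-2-[2,4-dimethoxy-6-(methoxymethoxy)phenyl]-2-(4-methoxyphenyl)acetic acid
Conditions: NaNO2, AcOH, DMSO, 35 °C
Reagents that add atoms: sodium nitrite, [Na+].[O-]N=O; water, O
Why: nitrite-mediated oxidative Nef-type conversion of a primary nitroalkane into the carboxylic acid under weakly acidic conditions; going through the acid avoids the configurationally labile 2,2-diarylacetaldehyde, so Ca should be preserved.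

Step 5
Reactants: 6 (S)-2-[2,4-dimethoxy-6-(methoxymethoxy)phenyl]-2-(4-methoxyphenyl)acetic acid
Product: 7 (S)-2-[2,4-dimethoxy-6-(methoxymethoxy)phenyl]-2-(4-methoxyphenyl)ethanol
Conditions: BH3·SMe2, THF, 0 °C to rt; MeOH
Reagents that add atoms: none
Why: borane reduction of a carboxylic acid to the primary alcohol proceeds without base and so without enolisation at Ca.

Step 6
Reactants: 7 (S)-2-[2,4-dimethoxy-6-(methoxymethoxy)phenyl]-2-(4-methoxyphenyl)ethanol
Product: 8 (S)-2-[2,4-dimethoxy-6-(methoxymethoxy)phenyl]-2-(4-methoxyphenyl)ethyl N,N-diisopropylcarbamate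
Conditions: i-Pr2NCOCl, Et3N, CH2Cl2, reflux
Reagents that add atoms: N,N-diisopropylcarbamoyl chloride, CC(C)N(C(C)C)C(Cl)=O
Why: O-carbamoylation gives the Hoppe carbamate needed for directed, sparteine-controlled α-lithiation.

Step 7
Reactants: 8 (S)-2-[2,4-dimethoxy-6-(methoxymethoxy)phenyl]-2-(4-methoxyphenyl)ethyl N,N-diisopropylcarbamate; 9 2-(5-chloro-2-methoxyphenyl)-4,4,5,5-tetramethyl-1,3,2-dioxaborolane
Product: 12 2-[(1R,2S)-1-(5-chloro-2-methoxyphenyl)-2-[2,4-dimethoxy-6-(methoxymethoxy)phenyl]-2-(4-methoxyphenyl)ethyl]-4,4,5,5-tetramethyl-1,3,2-dioxaborolane, via lithiated carbamate 10 (not isolated), via lithium boronate 11 (not isolated)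
Conditions: s-BuLi, (−)-sparteine, Et2O, −78 °C; 9, −78 °C; MgBr2·OEt2, −78 °C to 35 °C
Reagents that add atoms: none
Why: Hoppe–Aggarwal lithiation–borylation: s-BuLi/(−)-sparteine removes the pro-S proton to give the configurationally stable (S)-lithiated carbamate, the boronic ester adds with retention, and ring F migrates from boron to carbon with inversion (1,2-metallate rearrangement), so Cb is set by the reagent.

Step 8
Reactants: 12 the (1R,2S)-benzylic boronic ester; 13 1,3-bis(benzyloxy)-5-bromobenzene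
Product: 16 (1S,2S)-1-[3,5-bis(benzyloxy)phenyl]-1-(5-chloro-2-methoxyphenyl)-2-[2,4-dimethoxy-6-(methoxymethoxy)phenyl]-2-(4-methoxyphenyl)ethane, via aryllithium 14 (not isolated), via lithium boronate 15 (not isolated)
Conditions: 13, n-BuLi, THF, −78 °C; add 12, −78 °C to 0 °C; NBS, THF, −78 °C to rt
Reagents that add atoms: none
Why: Aggarwal's transition-metal-free stereospecific sp2–sp3 coupling: NBS brominates the aryl ring of the boronate (activated by its two meta alkoxy groups), which triggers 1,2-migration of the benzylic carbon with retention and rearomatisation by loss of bromide and boron, so ring B takes the place of boron at Cb.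

Step 9
Reactants: 16 the (1S,2S)-tetraarylethane with ring A methoxymethyl ether
Product: 17 2-[(1S,2S)-2-[3,5-bis(benzyloxy)phenyl]-2-(5-chloro-2-methoxyphenyl)-1-(4-methoxyphenyl)ethyl]-3,5-dimethoxyphenol
Conditions: HCl (3 M aq.), MeOH/THF, 50 °C
Reagents that add atoms: none
Why: acid-catalysed acetal cleavage removes the methoxymethyl group only; methyl and benzyl ethers are stable.

Step 10
Reactants: 17 the ring A phenol
Product: 18 2-[(1S,2S)-2-[3,5-bis(benzyloxy)phenyl]-2-(5-chloro-2-methoxyphenyl)-1-(4-methoxyphenyl)ethyl]-3,5-dimethoxyphenyl trifluoromethanesulfonate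
Conditions: Tf2O, pyridine, CH2Cl2, 0 °C
Reagents that add atoms: trifluoromethanesulfonic anhydride, O=S(=O)(OS(=O)(=O)C(F)(F)F)C(F)(F)F
Why: O-sulfonylation of the only free phenol gives the cross-coupling handle on ring A.

Step 11
Reactants: 18 the ring A triflate
Product: 19 2-[(1S,2S)-2-(5-chloro-2-methoxyphenyl)-2-(3,5-dihydroxyphenyl)-1-(4-methoxyphenyl)ethyl]-3,5-dimethoxyphenyl trifluoromethanesulfonate
Conditions: BCl3, C6Me5H, CH2Cl2, −78 °C; MeOH
Reagents that add atoms: none
Why: Lewis-acid debenzylation with pentamethylbenzene as benzyl-cation scavenger cleaves aryl benzyl ethers at −78 °C and leaves methyl ethers, the triflate and the chloride; it is done before the acid-sensitive stilbene exists.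

Step 12
Reactants: 19 the resorcinol triflate; 20 (E)-2-[2-(4-methoxyphenyl)ethenyl]-4,4,5,5-tetramethyl-1,3,2-dioxaborolane
Product: 21 5-[(1S,2S)-1-(5-chloro-2-methoxyphenyl)-2-{2,4-dimethoxy-6-[(E)-2-(4-methoxyphenyl)ethenyl]phenyl}-2-(4-methoxyphenyl)ethyl]benzene-1,3-diol
Conditions: PdCl2(dppf) (5 mol%), K3PO4, dioxane/H2O 10:1, 80 °C, degassed
Reagents that add atoms: none
Why: Suzuki–Miyaura coupling at the triflate (far more reactive than the electron-rich aryl chloride) transfers the alkenyl group with retention of the (E) geometry and tolerates the free resorcinol.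

Step 13
Reactants: 21 the seco stilbene
Product: 22 upper-half aryl chloride (Ca S, Cb S, Cc S, Cd S): seven-membered ring through Ca–Cb and Cc–B1, trans-dihydrofuran through ring B oxygen–Cd; methyl ethers on rings A (two), E, F and G; one free hydroxyl on ring B
Conditions: Ru(bpz)3(PF6)2 (2 mol%), (NH4)2S2O8 (2 equiv), MeCN (0.005 M), blue LEDs, rt, degassed
Reagents that add atoms: none
Why: Proposed new method: the excited Ru(bpz)3 dication is quenched by persulfate to the trivalent ruthenium complex, which takes one electron from the trialkoxystilbene (the most easily oxidised π-system), and the radical cation is attacked at Cc, the alkene carbon remote from ring G, by B1 of the tethered resorcinol in a 7-exo-trig C–C closure that leaves a 4-methoxybenzyl radical at Cd; a second one-electron oxidation gives the Cd cation, which the neighbouring phenol oxygen captures in a 5-exo-trig closure. The closest known reaction type is the intermolecular visible-light oxidative (3+2) cycloaddition of phenols with 4-methoxystyrenes and stilbenes to trans-2-aryl-2,3-dihydrobenzofurans; the resorcinol partner, the intramolecular mode and the seven-membered ring are new. One constitution is expected because B1 and its mirror carbon on the symmetrical resorcinol are equivalent, the carbon para to Cb cannot reach Cc, and the anisyl group directs carbon to Cc and oxygen to Cd (the same connectivity results if the phenol is oxidised first). Cc is set under substrate control: with the Ca–H bond near the plane of ring A and ring E turned away from the ortho methoxy group, the folded Ca–Cb tether should deliver B1 to the alkene face that places Cd on the side of the new ring opposite rings E and F. Cd is set trans to ring A on Cc, the lower-energy arrangement in the five-membered ring and the one restored by reversible ionisation at the anisyl carbon. The step needs chemoselective oxidation of the stilbene over the anisole, chloroanisole and resorcinol rings and high dilution against intermolecular stilbene dimerisation.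

Step 14
Reactants: 22 the upper-half aryl chloride
Product: 24 upper-half aryl chloride hexaacetate (all-S at Ca/Cb/Cc/Cd), via hexaphenol 23 (not isolated)
Conditions: BBr3, CH2Cl2, −78 °C to 0 °C; cold aq. NaHCO3; crude: Ac2O, pyridine, DMAP (cat.), rt
Reagents that add atoms: acetic anhydride, CC(=O)OC(C)=O
Why: Lewis-acid demethylation of the five aryl methyl ethers (any opening of the dihydrofuran at Cd is reversible and recloses trans), then acetylation of the crude air-sensitive hexaphenol to a stable, chromatographable Heck partner.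

**Lower half**

Step 15
Reactants: 25 2-bromo-4,6-dimethoxybenzaldehyde
Product: 26 2-bromo-6-hydroxy-4-methoxybenzaldehyde
Conditions: BCl3, CH2Cl2, −78 °C to 0 °C
Reagents that add atoms: none
Why: chelation-controlled mono-demethylation removes only the methyl ether ortho to the aldehyde.

Step 16
Reactants: 26 2-bromo-6-hydroxy-4-methoxybenzaldehyde; 27 4-methoxybenzyl chloride
Product: 28 2-bromo-4-methoxy-6-[(4-methoxybenzyl)oxy]benzaldehyde
Conditions: K2CO3, DMF, 60 °C
Reagents that add atoms: none
Why: Williamson ether synthesis installs the 4-methoxybenzyl group whose benzylic carbon becomes C2 of the dihydrobenzofuran.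

Step 17
Reactants: 28 2-bromo-4-methoxy-6-[(4-methoxybenzyl)oxy]benzaldehyde; 29 3,5-dimethoxyphenylmagnesium chloride
Product: 30 racemic {2-bromo-4-methoxy-6-[(4-methoxybenzyl)oxy]phenyl}(3,5-dimethoxyphenyl)methanol
Conditions: THF, −78 °C to 0 °C; aq. NH4Cl
Reagents that add atoms: none
Why: Grignard 1,2-addition to the aldehyde; the aryl bromide is inert to the arylmagnesium reagent at low temperature, and the new stereocentre is removed in the next step.

Step 18
Reactants: 30 the diaryl carbinol
Product: 31 {2-bromo-4-methoxy-6-[(4-methoxybenzyl)oxy]phenyl}(3,5-dimethoxyphenyl)methanone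
Conditions: Dess–Martin periodinane, CH2Cl2, rt
Reagents that add atoms: none
Why: Dess–Martin oxidation of a hindered benzhydrol to the benzophenone under neutral conditions.

Step 19
Reactants: 31 the diaryl ketone
Product: 32 hydrazone of 31 (E/Z mixture)
Conditions: N2H4·H2O, AcOH (cat.), n-BuOH, 110 °C
Reagents that add atoms: hydrazine, NN
Why: condensation of hydrazine with the ketone, forced by temperature because the carbonyl is flanked by two ortho substituents.

Step 20
Reactants: 32 the hydrazone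
Product: 34 (2R,3S)-4-bromo-3-(3,5-dimethoxyphenyl)-6-methoxy-2-(4-methoxyphenyl)-2,3-dihydrobenzofuran (2,3-cis), via diazo compound 33 (not isolated)
Conditions: MnO2, CH2Cl2, 0 °C; filtration; Rh2(S-PTAD)4 (1 mol%), CH2Cl2, −20 °C to rt
Reagents that add atoms: none
Why: oxidation of the hydrazone to the diaryldiazomethane and rhodium donor/donor carbene 1,5-insertion into the activated 4-methoxybenzylic C–H bond; the chiral carboxylate catalyst sets C3 (S) and the cis isomer is the expected kinetic product.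

Step 21
Reactants: 34 the cis-dihydrobenzofuran
Product: 36 (2S,3S)-4-bromo-2,3-trans-dihydrobenzofuran tetraacetate, via tetraphenol 35 (not isolated)
Conditions: BBr3, CH2Cl2, −78 °C to rt; aq. NaHCO3; crude: Ac2O, pyridine, DMAP (cat.), rt
Reagents that add atoms: acetic anhydride, CC(=O)OC(C)=O
Why: BBr3 cleaves the four methyl ethers and reversibly ionises the C2–O bond at the 4-oxybenzylic carbon, so C2 equilibrates to the more stable 2,3-trans isomer while C3 is untouched; acetylation caps the phenols.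

Step 22
Reactants: 36 the trans bromide tetraacetate
Product: 37 (2S,3S)-4-ethenyl-2,3-trans-dihydrobenzofuran tetraacetate
Conditions: Bu3SnCH=CH2, Pd(PPh3)4 (5 mol%), toluene, 100 °C
Reagents that add atoms: tributyl(vinyl)stannane, C=C[Sn](CCCC)(CCCC)CCCC
Why: Stille coupling vinylates the aryl bromide under neutral conditions that keep the aryl acetates.

**Fragment union**

Step 23
Reactants: 24 the upper-half aryl chloride hexaacetate; 37 the 4-ethenyl dihydrobenzofuran tetraacetate
Product: 38 decaacetate of the target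
Conditions: Pd2(dba)3 (2.5 mol%), [HP(t-Bu)3]BF4 (10 mol%), Cy2NMe, dioxane, 100 °C
Reagents that add atoms: none
Why: Mizoroki–Heck coupling of an aryl chloride with a styrene under Pd/P(t-Bu)3 catalysis; syn-insertion and β-hydride elimination give the (E)-stilbene and no stereocentre is touched.

Step 24
Reactants: 38 the decaacetate
Product: 39 target CNP0266373.2 (S at Ca, Cb, Cc, Cd and at C2 and C3 of the lower dihydrobenzofuran)
Conditions: K2CO3, MeOH/THF, 0 °C to rt, argon; then AcOH
Reagents that add atoms: none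
Why: base-catalysed transesterification of the ten aryl acetates to methyl acetate releases the polyphenol without acid, so neither dihydrofuran nor the stilbene is at risk.

**Compound list**
1 | 2-hydroxy-4,6-dimethoxybenzaldehyde | COc1cc(O)c(C=O)c(OC)c1 | starting material
2 | 2,4-dimethoxy-6-(methoxymethoxy)benzaldehyde | COCOc1cc(OC)cc(OC)c1C=O | intermediate
3 | (E)-1,5-dimethoxy-3-(methoxymethoxy)-2-(2-nitroethenyl)benzene | COCOc1cc(OC)cc(OC)c1/C=C/[N+](=O)[O-] | intermediate
4 | 4-methoxyphenylboronic acid | COc1ccc(B(O)O)cc1 | starting material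
5 | (S)-1,5-dimethoxy-3-(methoxymethoxy)-2-[1-(4-methoxyphenyl)-2-nitroethyl]benzene | COc1ccc(cc1)[C@@H](c1c(OC)cc(OC)cc1OCOC)C[N+](=O)[O-] | intermediate
6 | (S)-2-[2,4-dimethoxy-6-(methoxymethoxy)phenyl]-2-(4-methoxyphenyl)acetic acid | COc1ccc(cc1)[C@@H](c1c(OC)cc(OC)cc1OCOC)C(=O)O | intermediate
7 | (S)-2-[2,4-dimethoxy-6-(methoxymethoxy)phenyl]-2-(4-methoxyphenyl)ethanol | COc1ccc(cc1)[C@@H](c1c(OC)cc(OC)cc1OCOC)CO | intermediate
8 | (S)-2-[2,4-dimethoxy-6-(methoxymethoxy)phenyl]-2-(4-methoxyphenyl)ethyl N,N-diisopropylcarbamate | COc1ccc(cc1)[C@@H](c1c(OC)cc(OC)cc1OCOC)COC(=O)N(C(C)C)C(C)C | intermediate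
9 | 2-(5-chloro-2-methoxyphenyl)-4,4,5,5-tetramethyl-1,3,2-dioxaborolane | COc1ccc(Cl)cc1B1OC(C)(C)C(C)(C)O1 | starting material
10 | (1S,2S)-1-lithio derivative of 8 (sparteine complex; ligand not drawn) | COc1ccc(cc1)[C@@H](c1c(OC)cc(OC)cc1OCOC)[C@H]([Li])OC(=O)N(C(C)C)C(C)C | intermediate
11 | lithium boronate from 10 and 9 (boron bonded with retention) | COc1ccc(cc1)[C@@H](c1c(OC)cc(OC)cc1OCOC)[C@H]([B-]1(OC(C)(C)C(C)(C)O1)c1cc(Cl)ccc1OC)OC(=O)N(C(C)C)C(C)C.[Li+] | intermediate
12 | 2-[(1R,2S)-1-(5-chloro-2-methoxyphenyl)-2-[2,4-dimethoxy-6-(methoxymethoxy)phenyl]-2-(4-methoxyphenyl)ethyl]-4,4,5,5-tetramethyl-1,3,2-dioxaborolane | COc1ccc(cc1)[C@@H](c1c(OC)cc(OC)cc1OCOC)[C@@H](B1OC(C)(C)C(C)(C)O1)c1cc(Cl)ccc1OC | intermediate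
13 | 1,3-bis(benzyloxy)-5-bromobenzene | Brc1cc(OCc2ccccc2)cc(OCc2ccccc2)c1 | starting material
14 | 3,5-bis(benzyloxy)phenyllithium | [Li]c1cc(OCc2ccccc2)cc(OCc2ccccc2)c1 | intermediate
15 | lithium boronate from 12 and 14 | COc1ccc(cc1)[C@@H](c1c(OC)cc(OC)cc1OCOC)[C@@H]([B-]1(OC(C)(C)C(C)(C)O1)c1cc(OCc2ccccc2)cc(OCc2ccccc2)c1)c1cc(Cl)ccc1OC.[Li+] | intermediate
16 | (1S,2S)-1-[3,5-bis(benzyloxy)phenyl]-1-(5-chloro-2-methoxyphenyl)-2-[2,4-dimethoxy-6-(methoxymethoxy)phenyl]-2-(4-methoxyphenyl)ethane | COc1ccc(cc1)[C@@H](c1c(OC)cc(OC)cc1OCOC)[C@@H](c1cc(OCc2ccccc2)cc(OCc2ccccc2)c1)c1cc(Cl)ccc1OC | intermediate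
17 | 2-[(1S,2S)-2-[3,5-bis(benzyloxy)phenyl]-2-(5-chloro-2-methoxyphenyl)-1-(4-methoxyphenyl)ethyl]-3,5-dimethoxyphenol | COc1ccc(cc1)[C@@H](c1c(OC)cc(OC)cc1O)[C@@H](c1cc(OCc2ccccc2)cc(OCc2ccccc2)c1)c1cc(Cl)ccc1OC | intermediate
18 | trifluoromethanesulfonate of 17 | COc1ccc(cc1)[C@@H](c1c(OC)cc(OC)cc1OS(=O)(=O)C(F)(F)F)[C@@H](c1cc(OCc2ccccc2)cc(OCc2ccccc2)c1)c1cc(Cl)ccc1OC | intermediate
19 | 2-[(1S,2S)-2-(5-chloro-2-methoxyphenyl)-2-(3,5-dihydroxyphenyl)-1-(4-methoxyphenyl)ethyl]-3,5-dimethoxyphenyl trifluoromethanesulfonate | COc1ccc(cc1)[C@@H](c1c(OC)cc(OC)cc1OS(=O)(=O)C(F)(F)F)[C@@H](c1cc(O)cc(O)c1)c1cc(Cl)ccc1OC | intermediate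
20 | (E)-2-[2-(4-methoxyphenyl)ethenyl]-4,4,5,5-tetramethyl-1,3,2-dioxaborolane | COc1ccc(/C=C/B2OC(C)(C)C(C)(C)O2)cc1 | starting material
21 | 5-[(1S,2S)-1-(5-chloro-2-methoxyphenyl)-2-{2,4-dimethoxy-6-[(E)-2-(4-methoxyphenyl)ethenyl]phenyl}-2-(4-methoxyphenyl)ethyl]benzene-1,3-diol (seco stilbene) | COc1ccc(cc1)[C@@H](c1c(OC)cc(OC)cc1/C=C/c1ccc(OC)cc1)[C@@H](c1cc(O)cc(O)c1)c1cc(Cl)ccc1OC | intermediate
22 | upper-half aryl chloride, pentamethyl ether with one free ring B hydroxyl (Ca S, Cb S, Cc S, Cd S) | COc1ccc([C@H]2c3c(OC)cc(OC)cc3[C@H]3c4c(cc(O)cc4[C@H]2c2cc(Cl)ccc2OC)O[C@@H]3c2ccc(OC)cc2)cc1 | intermediate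
23 | upper-half aryl chloride hexaphenol | Oc1ccc([C@H]2c3c(O)cc(O)cc3[C@H]3c4c(cc(O)cc4[C@H]2c2cc(Cl)ccc2O)O[C@@H]3c2ccc(O)cc2)cc1 | intermediate
24 | upper-half aryl chloride hexaacetate | CC(=O)Oc1ccc([C@H]2c3c(OC(C)=O)cc(OC(C)=O)cc3[C@H]3c4c(cc(OC(C)=O)cc4[C@H]2c2cc(Cl)ccc2OC(C)=O)O[C@@H]3c2ccc(OC(C)=O)cc2)cc1 | intermediate
25 | 2-bromo-4,6-dimethoxybenzaldehyde | COc1cc(Br)c(C=O)c(OC)c1 | starting material
26 | 2-bromo-6-hydroxy-4-methoxybenzaldehyde | COc1cc(O)c(C=O)c(Br)c1 | intermediate
27 | 4-methoxybenzyl chloride | COc1ccc(CCl)cc1 | starting material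
28 | 2-bromo-4-methoxy-6-[(4-methoxybenzyl)oxy]benzaldehyde | COc1ccc(COc2cc(OC)cc(Br)c2C=O)cc1 | intermediate
29 | 3,5-dimethoxyphenylmagnesium chloride (THF solution) | COc1cc(OC)cc([Mg]Cl)c1 | starting material
30 | racemic {2-bromo-4-methoxy-6-[(4-methoxybenzyl)oxy]phenyl}(3,5-dimethoxyphenyl)methanol | COc1ccc(COc2cc(OC)cc(Br)c2C(O)c2cc(OC)cc(OC)c2)cc1 | intermediate
31 | {2-bromo-4-methoxy-6-[(4-methoxybenzyl)oxy]phenyl}(3,5-dimethoxyphenyl)methanone | COc1ccc(COc2cc(OC)cc(Br)c2C(=O)c2cc(OC)cc(OC)c2)cc1 | intermediate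
32 | hydrazone of 31 (E/Z mixture) | COc1ccc(COc2cc(OC)cc(Br)c2C(=NN)c2cc(OC)cc(OC)c2)cc1 | intermediate
33 | {2-bromo-4-methoxy-6-[(4-methoxybenzyl)oxy]phenyl}(3,5-dimethoxyphenyl)diazomethane | COc1ccc(COc2cc(OC)cc(Br)c2C(=[N+]=[N-])c2cc(OC)cc(OC)c2)cc1 | intermediate
34 | (2R,3S)-4-bromo-3-(3,5-dimethoxyphenyl)-6-methoxy-2-(4-methoxyphenyl)-2,3-dihydrobenzofuran (cis) | Brc1cc(OC)cc2c1[C@H](c1cc(OC)cc(OC)c1)[C@H](c1ccc(OC)cc1)O2 | intermediate
35 | (2S,3S)-4-bromo-3-(3,5-dihydroxyphenyl)-2-(4-hydroxyphenyl)-2,3-dihydrobenzofuran-6-ol (trans) | Brc1cc(O)cc2c1[C@H](c1cc(O)cc(O)c1)[C@@H](c1ccc(O)cc1)O2 | intermediate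
36 | tetraacetate of 35 | Brc1cc(OC(C)=O)cc2c1[C@H](c1cc(OC(C)=O)cc(OC(C)=O)c1)[C@@H](c1ccc(OC(C)=O)cc1)O2 | intermediate
37 | (2S,3S)-4-ethenyl-2,3-trans-dihydrobenzofuran tetraacetate | C=Cc1cc(OC(C)=O)cc2c1[C@H](c1cc(OC(C)=O)cc(OC(C)=O)c1)[C@@H](c1ccc(OC(C)=O)cc1)O2 | intermediate
38 | decaacetate of the target | CC(=O)Oc1ccc([C@H]2c3c(OC(C)=O)cc(OC(C)=O)cc3[C@H]3c4c(cc(OC(C)=O)cc4[C@H]2c2cc(/C=C/c4cc(OC(C)=O)cc5c4[C@H](c4cc(OC(C)=O)cc(OC(C)=O)c4)[C@@H](c4ccc(OC(C)=O)cc4)O5)ccc2OC(C)=O)O[C@@H]3c2ccc(OC(C)=O)cc2)cc1 | intermediate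
39 | CNP0266373.2 | Oc1ccc([C@H]2c3c(O)cc(O)cc3[C@H]3c4c(cc(O)cc4[C@H]2c2cc(/C=C/c4cc(O)cc5c4[C@H](c4cc(O)cc(O)c4)[C@@H](c4ccc(O)cc4)O5)ccc2O)O[C@@H]3c2ccc(O)cc2)cc1 | target

**Step count**
Total: 24 steps. Longest linear sequence: 16 steps (steps 1–14, 23, 24); the lower branch is steps 15–22.

**Steps most likely to fail**

Step 13. The radical-cation C–C closure may show poor facial selectivity at Cc, the free resorcinol or the product phenol may be oxidised in competition, or the stilbene may dimerise intermolecularly. Fallback by stepwise polar chemistry, setting out from 21: epoxidation of the stilbene with dimethyldioxirane (acetone/CH2Cl2, −40 °C) gives the acid-labile trans-epoxide F1, used crude. Sc(OTf)3 (CH2Cl2, −78 °C to 0 °C) then promotes intramolecular epoxide–arene Friedel–Crafts alkylation by B1 at Cc, closing the seven-membered ring to the benzylic alcohol F2. TsOH·H2O (CH2Cl2, rt) ionises the 4-methoxybenzylic alcohol at Cd and the neighbouring phenol oxygen closes the dihydrofuran under thermodynamic (trans) control. The sequence comes back to the route at 22.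

Step 7. s-BuLi may remove the doubly benzylic Ca–H (followed by β-elimination of the carbamate) or lithiate ring A ortho to the methoxymethoxy group instead of the carbamate α-position, and the 1,2-migration may be slow in the congested boronate. Fallback without a C–H deprotonation, setting out from 7: buffered Dess–Martin oxidation (NaHCO3, CH2Cl2, 0 °C) gives aldehyde F3, which is used at once at −78 °C with Bu3SnLi (weakly basic, so enolisation at Ca is avoided) to give the α-hydroxystannanes F4. Carbamoylation (i-Pr2NCOCl, Et3N, DMAP) and chromatographic separation of the carbinol epimers gives the (1S,2S)-α-stannyl carbamate F5. Tin–lithium exchange (n-BuLi, Et2O, −78 °C, retention) regenerates lithiated carbamate 10, which is borylated with 9 as in step 7; the sequence comes back to the route at 12.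

Step 8. NBS may brominate the very electron-rich ring A instead of the boronate, the hindered boronate may form incompletely, or configuration at the benzylic carbon may erode through single-electron pathways. Fallback by palladium catalysis, setting out from 12: 1,3-bis(benzyloxy)-5-iodobenzene F6 is made from 13 by copper-catalysed halogen exchange (CuI, NaI, N,N′-dimethylethylenediamine, dioxane, 110 °C). F6 is coupled with 12 in a stereoretentive Suzuki–Miyaura reaction of the secondary benzylic boronic ester (Pd2(dba)3, PPh3, Ag2O, DME, 85 °C); the sequence comes back to the route at 16.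

**Further compounds**
F1 | step 13 | trans-epoxide of seco stilbene 21 (both epoxide faces; epoxide carbons not assigned) | COc1ccc(cc1)[C@@H](c1c(OC)cc(OC)cc1C1OC1c1ccc(OC)cc1)[C@@H](c1cc(O)cc(O)c1)c1cc(Cl)ccc1OC
F2 | step 13 | seven-membered-ring benzylic alcohol (Cc–B1 bond formed, Cd–OH epimers, ring B resorcinol free) | COc1ccc([C@H]2c3c(OC)cc(OC)cc3[C@H](C(O)c3ccc(OC)cc3)c3c(O)cc(O)cc3[C@H]2c2cc(Cl)ccc2OC)cc1
F3 | step 7 | (S)-2-[2,4-dimethoxy-6-(methoxymethoxy)phenyl]-2-(4-methoxyphenyl)acetaldehyde | COc1ccc(cc1)[C@@H](c1c(OC)cc(OC)cc1OCOC)C=O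
F4 | step 7 | (2S)-2-[2,4-dimethoxy-6-(methoxymethoxy)phenyl]-2-(4-methoxyphenyl)-1-(tributylstannyl)ethanol (carbinol epimers) | COc1ccc(cc1)[C@@H](c1c(OC)cc(OC)cc1OCOC)C(O)[Sn](CCCC)(CCCC)CCCC
F5 | step 7 | (1S,2S)-2-[2,4-dimethoxy-6-(methoxymethoxy)phenyl]-2-(4-methoxyphenyl)-1-(tributylstannyl)ethyl N,N-diisopropylcarbamate | COc1ccc(cc1)[C@@H](c1c(OC)cc(OC)cc1OCOC)[C@H]([Sn](CCCC)(CCCC)CCCC)OC(=O)N(C(C)C)C(C)C
F6 | step 8 | 1,3-bis(benzyloxy)-5-iodobenzene | Ic1cc(OCc2ccccc2)cc(OCc2ccccc2)c1
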